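## Retrosynthetic overview

1. Ballotiquinone ⇐ its 12-O-methyl ether (hydrolysis) ⇐ 11,12,14-trimethoxy arene (oxidative demethylation) ⇐ tetracyclic 1,7-diketone (one reduction sets C1 and C7).
2. Ring B is closed last: C7–C8 by intramolecular Friedel–Crafts acylation, after C10=C20 has been made by an intermolecular aldol condensation that joins a ring A enone lactone (enolate at C10) to a ring C benzaldehyde (C20).
3. Ring A: Diels–Alder of a 2-silyloxybutadiene onto an (R)-γ-silyloxymethyl butenolide from D-glutamic acid (C6 controls C5 and C4), then C4 methylation and Saegusa oxidation so that only C10 can enolise.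
4. Ring C aldehyde: 1,2,4-trimethoxybenzene by two directed lithiations (acetone, then DMF).
5. Order of ring formation: γ-lactone (chiral pool) → ring A → ring C attached by the aldol → ring B.

Assumption: atom labels C1–C20 are the icetexane positions of the target (ring A = C1–C5 and C10; ring B = C5–C10 and C20; ring C = C8, C9, C11–C14; C18 = methyl on C4; C19 = lactone carbonyl); the target is (1R,4S,5R,6R,7S); every step ends with a standard aqueous work-up.

## Route

Step 1
Reactants: 1 1,2,4-trimethoxybenzene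
Product: 3 2-(2,3,6-trimethoxyphenyl)propan-2-ol, via aryllithium 2 (not isolated)
Conditions: n-BuLi, THF, 0 °C; acetone, −78 °C → rt; H2O
Reagents that add atoms: acetone, CC(C)=O
Why: Directed ortho-metalation removes the ring hydrogen flanked by two methoxy groups, the most acidic position, and carbonyl addition of the aryllithium to acetone installs the three carbons of the future isopropyl group at C13.

Step 2
Reactants: 3 2-(2,3,6-trimethoxyphenyl)propan-2-ol
Product: 4 1,2,4-trimethoxy-3-(propan-2-yl)benzene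
Conditions: Et3SiH, CF3CO2H, CH2Cl2, 0 °C → rt
Reagents that add atoms: none
Why: Ionic hydrogenation works because the tertiary benzylic alcohol ionises in acid to a cation stabilised by the electron-rich ring and is trapped by hydride from the silane.

Step 3
Reactants: 4 1,2,4-trimethoxy-3-(propan-2-yl)benzene
Product: 6 2,3,5-trimethoxy-4-(propan-2-yl)benzaldehyde, via aryllithium 5 (not isolated)
Conditions: n-BuLi, TMEDA, Et2O, 0 °C → rt; DMF, −78 °C → rt; aq. HCl
Reagents that add atoms: N,N-dimethylformamide, CN(C)C=O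
Why: Directed ortho-metalation followed by formylation should go to the hydrogen next to the vicinal dimethoxy pair (future C9), which is acidified by an ortho and a meta oxygen, leaving C8–H free and placing the C20 aldehyde.

Step 4
Reactants: 7 D-glutamic acid
Product: 9 (2R)-5-oxooxolane-2-carboxylic acid, via diazonium salt 8 (not isolated)
Conditions: NaNO2, aq. HCl, 0 °C → rt
Reagents that add atoms: none
Why: Diazotisation with neighbouring-group participation displaces nitrogen first by the α-carboxylate and then by the γ-carboxylate, a double inversion that gives the γ-lactone with net retention, so C6 comes from the chiral pool as R.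

Step 5
Reactants: 9 (2R)-5-oxooxolane-2-carboxylic acid
Product: 10 (5R)-5-(hydroxymethyl)oxolan-2-one
Conditions: BH3·SMe2, THF, 0 °C → rt; MeOH
Reagents that add atoms: none
Why: Chemoselective borane reduction takes the free carboxylic acid (through an acyloxyborane) much faster than the lactone and gives the future C7 carbinol without touching the stereocentre.

Step 6
Reactants: 10 (5R)-5-(hydroxymethyl)oxolan-2-one
Product: 11 (5R)-5-{[tert-butyl(diphenyl)silyl]oxymethyl}oxolan-2-one
Conditions: t-BuPh2SiCl, imidazole, DMF, rt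
Reagents that add atoms: tert-butyl(chloro)diphenylsilane, CC(C)(C)[Si](Cl)(c1ccccc1)c1ccccc1
Why: Imidazole-promoted silylation protects the primary C7 hydroxyl as an ether that survives strong base, heat and the later palladium and rhodium steps.

Step 7
Reactants: 11 (5R)-5-{[tert-butyl(diphenyl)silyl]oxymethyl}oxolan-2-one
Product: 13 (5R)-5-{[tert-butyl(diphenyl)silyl]oxymethyl}-3-(phenylselanyl)oxolan-2-one (both C3 epimers), via lithium enolate 12 (not isolated)
Conditions: LiN(iPr)2, THF, −78 °C; PhSeBr, −78 °C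
Reagents that add atoms: benzeneselenenyl bromide, Br[Se]c1ccccc1
Why: α-Selenenylation of the lactone enolate places selenium on the future C4, and the C6 stereocentre is not part of the enolate and stays intact.

Step 8
Reactants: 13 (5R)-5-{[tert-butyl(diphenyl)silyl]oxymethyl}-3-(phenylselanyl)oxolan-2-one
Product: 15 (5R)-5-{[tert-butyl(diphenyl)silyl]oxymethyl}furan-2(5H)-one, via selenoxide 14 (not isolated)
Conditions: 30% aq. H2O2, pyridine, CH2Cl2, 0 °C → rt
Reagents that add atoms: none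
Why: Selenoxide syn-elimination can only go toward the C5 hydrogens and gives the butenolide under mild conditions that do not epimerise the γ-stereocentre C6.

Step 9
Reactants: 16 but-3-en-2-one
Product: 17 (buta-1,3-dien-2-yloxy)(tert-butyl)dimethylsilane
Conditions: t-BuMe2SiOTf, Et3N, Et2O, 0 °C
Reagents that add atoms: tert-butyldimethylsilyl trifluoromethanesulfonate, CC(C)(C)[Si](C)(C)OS(=O)(=O)C(F)(F)F
Why: Soft enolisation and O-silylation (silyl enol ether formation) of the enone gives the 2-silyloxydiene that will supply C10, C1, C2 and C3 of ring A.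

Step 10
Reactants: 15 (5R)-5-{[tert-butyl(diphenyl)silyl]oxymethyl}furan-2(5H)-one; 17 (buta-1,3-dien-2-yloxy)(tert-butyl)dimethylsilane
Product: 18 (3R,3aR,7aS)-5-{[tert-butyl(dimethyl)silyl]oxy}-3-{[tert-butyl(diphenyl)silyl]oxymethyl}-3a,4,7,7a-tetrahydroisobenzofuran-1(3H)-one
Conditions: toluene, BHT (cat.), 150 °C, sealed tube
Reagents that add atoms: none
Why: The thermal Diels–Alder cycloaddition adds the diene suprafacially to the butenolide face anti to the C6 silyloxymethyl group (cis ring fusion, C5 set as R with H4 cis to H5), and the nucleophilic diene terminus bonds to the lactone β-carbon so that the silyl enol ether is C1=C2.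

Step 11
Reactants: 18 Diels–Alder adduct (cis-fused silyl enol ether lactone)
Product: 20 (3R,3aR,7aS)-5-{[tert-butyl(dimethyl)silyl]oxy}-3-{[tert-butyl(diphenyl)silyl]oxymethyl}-7a-methyl-3a,4,7,7a-tetrahydroisobenzofuran-1(3H)-one, via lithium enolate 19 (not isolated)
Conditions: LiN(iPr)2, THF, −78 °C; MeI, −78 → −40 °C
Reagents that add atoms: iodomethane, CI
Why: Enolate alkylation of the ring-fusion lactone enolate takes place on the convex face, cis to H5 and away from ring A, which keeps the cis fusion and sets quaternary C4 as S with the methyl trans to C10.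

Step 12
Reactants: 20 methylated silyl enol ether lactone
Product: 21 (3R,3aR,7aS)-3-{[tert-butyl(diphenyl)silyl]oxymethyl}-7a-methyl-3a,4-dihydroisobenzofuran-1,5(3H,7aH)-dione
Conditions: Pd(OAc)2 (1.1 equiv), MeCN, 40 °C
Reagents that add atoms: none
Why: Saegusa–Ito oxidation turns the regiodefined C1=C2 silyl enol ether, through an oxa-π-allyl complex of divalent palladium and β-hydride elimination, into the C2=C3 enone, which leaves C10 as the only enolisable carbon.

Step 13
Reactants: 21 ring A enone lactone; 6 2,3,5-trimethoxy-4-(propan-2-yl)benzaldehyde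
Product: 23 (3R,3aR,7aS)-3-{[tert-butyl(diphenyl)silyl]oxymethyl}-4-{hydroxy[2,3,5-trimethoxy-4-(propan-2-yl)phenyl]methyl}-7a-methyl-3a,4-dihydroisobenzofuran-1,5(3H,7aH)-dione (epimer mixture at the two new centres), via lithium dienolate 22 (not isolated)
Conditions: LiN(iPr)2, THF, −78 °C; 6, −78 °C; AcOH
Reagents that add atoms: none
Why: In this intermolecular directed aldol addition deprotonation can only occur at C10 (C4 is quaternary and C2 is vinylic), and the lithium dienolate adds to the aldehyde to form the C10–C20 bond that joins the two fragments, the two new centres being removed in the next step.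

Step 14
Reactants: 23 aldol adduct
Product: 25 (3R,3aR,4E,7aS)-3-{[tert-butyl(diphenyl)silyl]oxymethyl}-7a-methyl-4-{[2,3,5-trimethoxy-4-(propan-2-yl)phenyl]methylidene}-3a,4-dihydroisobenzofuran-1,5(3H,7aH)-dione, via mesylate 24 (not isolated)
Conditions: MsCl, Et3N, CH2Cl2, 0 °C; DBU, rt
Reagents that add atoms: none
Why: Mesylation and E1cB elimination complete the aldol condensation and give the thermodynamically preferred E benzylidene ketone, in which the aryl group lies cis to C5 as ring B requires.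

Step 15
Reactants: 25 cross-conjugated dienone
Product: 26 (3R,3aR,4E,7aS)-3-{[tert-butyl(diphenyl)silyl]oxymethyl}-7a-methyl-4-{[2,3,5-trimethoxy-4-(propan-2-yl)phenyl]methylidene}-3a,6,7,7a-tetrahydroisobenzofuran-1,5(3H,4H)-dione
Conditions: H2 (1 atm), RhCl(PPh3)3 (5 mol %), benzene/EtOH, rt
Reagents that add atoms: none
Why: Chemoselective homogeneous hydrogenation reduces the cis-disubstituted C2=C3 bond and leaves the trisubstituted, aryl-conjugated C10=C20 bond, the same selectivity that this catalyst shows for cross-conjugated cyclohexadienones.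

Step 16
Reactants: 26 benzylidene ketone silyl ether
Product: 27 (3R,3aR,4E,7aS)-3-(hydroxymethyl)-7a-methyl-4-{[2,3,5-trimethoxy-4-(propan-2-yl)phenyl]methylidene}-3a,6,7,7a-tetrahydroisobenzofuran-1,5(3H,4H)-dione
Conditions: HF·pyridine, pyridine, THF, 0 °C → rt
Reagents that add atoms: none
Why: Fluoride-mediated desilylation under buffered acidic conditions frees the primary C7 alcohol without generating an alkoxide that could translactonise.

Step 17
Reactants: 27 primary alcohol
Product: 29 (3R,3aR,4E,7aS)-7a-methyl-1,5-dioxo-4-{[2,3,5-trimethoxy-4-(propan-2-yl)phenyl]methylidene}octahydroisobenzofuran-3-carboxylic acid (lactone numbering kept), via aldehyde 28 (not isolated)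
Conditions: TEMPO (20 mol %), PhI(OAc)2 (2.5 equiv), MeCN/H2O, rt
Reagents that add atoms: water, O
Why: Nitroxyl-catalysed oxidation takes the primary alcohol to the aldehyde and, through its hydrate, to the carboxylic acid at neutral pH, so C6 is not epimerised and the electron-rich ring is untouched.

Step 18
Reactants: 29 carboxylic acid
Product: 31 (4S,5R,6R)-11,12,14-trimethoxy-1,7-dioxo-9(10→20)-abeo-abieta-8,10(20),11,13-tetraen-19,6-olide, via acid chloride 30 (not isolated)
Conditions: (COCl)2, DMF (cat.), CH2Cl2, 0 °C → rt; SnCl4, CH2Cl2 (high dilution), −40 → 0 °C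
Reagents that add atoms: none
Why: Intramolecular Friedel–Crafts acylation attacks C8, the only unsubstituted ring position and the one activated by the para C12 and ortho C14 methoxy groups, and closes the seven-membered ring B as the C7 ketone.

Step 19
Reactants: 31 tetracyclic 1,7-diketone
Product: 32 (1R,4S,5R,6R,7S)-1,7-dihydroxy-11,12,14-trimethoxy-9(10→20)-abeo-abieta-8,10(20),11,13-tetraen-19,6-olide
Conditions: (S)-2-methyl-CBS-oxazaborolidine (0.5 equiv), catecholborane, toluene/CH2Cl2, −78 → −40 °C; MeOH; aq. NaHCO3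
Reagents that add atoms: none
Why: In this Corey–Bakshi–Shibata reduction the S catalyst delivers hydride so that hydroxyl, the larger unsaturated substituent (the C10 alkene at C1, the aryl carbon C8 at C7) and the smaller sp3 substituent run clockwise, which gives 1R and 7S and agrees with substrate control (attack at C1 anti to the axial C5–C6 bond, attack at C7 anti to the C6–O bond).

Step 20
Reactants: 32 trimethoxy diol
Product: 33 (1R,4S,5R,6R,7S)-1,7-dihydroxy-12-methoxy-11,14-dioxo-9(10→20)-abeo-abieta-8,10(20),12-trien-19,6-olide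
Conditions: (NH4)2Ce(NO3)6 (2.5 equiv), MeCN/H2O, 0 °C
Reagents that add atoms: water, O
Why: Oxidative demethylation by tetravalent cerium (single-electron oxidation of the ring, then attack of water) converts the para-related C11 and C14 methoxy groups into the 11,14-quinone and leaves the C12 methoxy as a vinylogous ester.

Step 21
Reactants: 33 12-O-methylballotiquinone
Product: 34 ballotiquinone
Conditions: 0.2 M aq. NaOH, THF, 0 °C; 1 M HCl to pH 2, rt
Reagents that add atoms: sodium hydroxide, [Na+].[OH-]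
Why: Addition–elimination hydrolysis of the vinylogous methyl ester puts hydroxide on C12 and expels methoxide to give the stabilised hydroxyquinone anion, and acidification re-closes any opened lactone and releases the target with all five stereocentres unchanged.

## Compound list

1 | 1,2,4-trimethoxybenzene | COc1ccc(OC)c(OC)c1 | starting material
2 | (2,3,6-trimethoxyphenyl)lithium | [Li]c1c(OC)ccc(OC)c1OC | intermediate
3 | 2-(2,3,6-trimethoxyphenyl)propan-2-ol | CC(C)(O)c1c(OC)ccc(OC)c1OC | intermediate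
4 | 1,2,4-trimethoxy-3-(propan-2-yl)benzene | CC(C)c1c(OC)ccc(OC)c1OC | intermediate
5 | [2,3,5-trimethoxy-4-(propan-2-yl)phenyl]lithium | CC(C)c1c(OC)cc([Li])c(OC)c1OC | intermediate
6 | 2,3,5-trimethoxy-4-(propan-2-yl)benzaldehyde | CC(C)c1c(OC)cc(C=O)c(OC)c1OC | intermediate
7 | D-glutamic acid, (2R)-2-aminopentanedioic acid | N[C@H](CCC(=O)O)C(=O)O | starting material
8 | (1R)-1,3-dicarboxypropane-1-diazonium chloride | [Cl-].N#[N+][C@H](CCC(=O)O)C(=O)O | intermediate
9 | (2R)-5-oxooxolane-2-carboxylic acid | OC(=O)[C@@H]1OC(=O)CC1 | intermediate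
10 | (5R)-5-(hydroxymethyl)oxolan-2-one | OC[C@@H]1OC(=O)CC1 | intermediate
11 | (5R)-5-{[tert-butyl(diphenyl)silyl]oxymethyl}oxolan-2-one | CC(C)(C)[Si](c1ccccc1)(c1ccccc1)OC[C@@H]1OC(=O)CC1 | intermediate
12 | lithium enolate of 11 | CC(C)(C)[Si](c1ccccc1)(c1ccccc1)OC[C@@H]1OC(O[Li])=CC1 | intermediate
13 | (5R)-5-{[tert-butyl(diphenyl)silyl]oxymethyl}-3-(phenylselanyl)oxolan-2-one (both C3 epimers) | CC(C)(C)[Si](c1ccccc1)(c1ccccc1)OC[C@@H]1OC(=O)C([Se]c2ccccc2)C1 | intermediate
14 | (5R)-3-(benzeneseleninyl)-5-{[tert-butyl(diphenyl)silyl]oxymethyl}oxolan-2-one | CC(C)(C)[Si](c1ccccc1)(c1ccccc1)OC[C@@H]1OC(=O)C([Se](=O)c2ccccc2)C1 | intermediate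
15 | (5R)-5-{[tert-butyl(diphenyl)silyl]oxymethyl}furan-2(5H)-one | CC(C)(C)[Si](c1ccccc1)(c1ccccc1)OC[C@@H]1OC(=O)C=C1 | intermediate
16 | but-3-en-2-one | CC(=O)C=C | starting material
17 | (buta-1,3-dien-2-yloxy)(tert-butyl)dimethylsilane | C=CC(=C)O[Si](C)(C)C(C)(C)C | intermediate
18 | (3R,3aR,7aS)-5-{[tert-butyl(dimethyl)silyl]oxy}-3-{[tert-butyl(diphenyl)silyl]oxymethyl}-3a,4,7,7a-tetrahydroisobenzofuran-1(3H)-one | CC(C)(C)[Si](c1ccccc1)(c1ccccc1)OC[C@@H]1OC(=O)[C@H]3CC=C(O[Si](C)(C)C(C)(C)C)C[C@@H]13 | intermediate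
19 | lithium enolate of 18 (lactone C19–O–Li, C19=C4) | CC(C)(C)[Si](c1ccccc1)(c1ccccc1)OC[C@@H]1OC(O[Li])=C3CC=C(O[Si](C)(C)C(C)(C)C)C[C@@H]13 | intermediate
20 | (3R,3aR,7aS)-5-{[tert-butyl(dimethyl)silyl]oxy}-3-{[tert-butyl(diphenyl)silyl]oxymethyl}-7a-methyl-3a,4,7,7a-tetrahydroisobenzofuran-1(3H)-one | CC(C)(C)[Si](c1ccccc1)(c1ccccc1)OC[C@@H]1OC(=O)[C@@]3(C)CC=C(O[Si](C)(C)C(C)(C)C)C[C@@H]13 | intermediate
21 | (3R,3aR,7aS)-3-{[tert-butyl(diphenyl)silyl]oxymethyl}-7a-methyl-3a,4-dihydroisobenzofuran-1,5(3H,7aH)-dione | CC(C)(C)[Si](c1ccccc1)(c1ccccc1)OC[C@@H]1OC(=O)[C@@]3(C)C=CC(=O)C[C@@H]13 | intermediate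
22 | lithium dienolate of 21 (C1–O–Li, C1=C10) | CC(C)(C)[Si](c1ccccc1)(c1ccccc1)OC[C@@H]1OC(=O)[C@@]3(C)C=CC(O[Li])=C[C@@H]13 | intermediate
23 | (3R,3aR,7aS)-3-{[tert-butyl(diphenyl)silyl]oxymethyl}-4-{hydroxy[2,3,5-trimethoxy-4-(propan-2-yl)phenyl]methyl}-7a-methyl-3a,4-dihydroisobenzofuran-1,5(3H,7aH)-dione (epimer mixture at the two new centres) | CC(C)(C)[Si](c1ccccc1)(c1ccccc1)OC[C@@H]1OC(=O)[C@@]3(C)C=CC(=O)C(C(O)c2cc(OC)c(C(C)C)c(OC)c2OC)[C@@H]13 | intermediate
24 | methanesulfonate of 23 | CC(C)(C)[Si](c1ccccc1)(c1ccccc1)OC[C@@H]1OC(=O)[C@@]3(C)C=CC(=O)C(C(OS(C)(=O)=O)c2cc(OC)c(C(C)C)c(OC)c2OC)[C@@H]13 | intermediate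
25 | (3R,3aR,4E,7aS)-3-{[tert-butyl(diphenyl)silyl]oxymethyl}-7a-methyl-4-{[2,3,5-trimethoxy-4-(propan-2-yl)phenyl]methylidene}-3a,4-dihydroisobenzofuran-1,5(3H,7aH)-dione | CC(C)(C)[Si](c1ccccc1)(c1ccccc1)OC[C@@H]1OC(=O)[C@@]3(C)C=CC(=O)/C(=C/c2cc(OC)c(C(C)C)c(OC)c2OC)[C@@H]13 | intermediate
26 | (3R,3aR,4E,7aS)-3-{[tert-butyl(diphenyl)silyl]oxymethyl}-7a-methyl-4-{[2,3,5-trimethoxy-4-(propan-2-yl)phenyl]methylidene}-3a,6,7,7a-tetrahydroisobenzofuran-1,5(3H,4H)-dione | CC(C)(C)[Si](c1ccccc1)(c1ccccc1)OC[C@@H]1OC(=O)[C@@]3(C)CCC(=O)/C(=C/c2cc(OC)c(C(C)C)c(OC)c2OC)[C@@H]13 | intermediate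
27 | (3R,3aR,4E,7aS)-3-(hydroxymethyl)-7a-methyl-4-{[2,3,5-trimethoxy-4-(propan-2-yl)phenyl]methylidene}-3a,6,7,7a-tetrahydroisobenzofuran-1,5(3H,4H)-dione | OC[C@@H]1OC(=O)[C@@]3(C)CCC(=O)/C(=C/c2cc(OC)c(C(C)C)c(OC)c2OC)[C@@H]13 | intermediate
28 | (3R,3aR,4E,7aS)-7a-methyl-1,5-dioxo-4-{[2,3,5-trimethoxy-4-(propan-2-yl)phenyl]methylidene}octahydroisobenzofuran-3-carbaldehyde | O=C[C@@H]1OC(=O)[C@@]3(C)CCC(=O)/C(=C/c2cc(OC)c(C(C)C)c(OC)c2OC)[C@@H]13 | intermediate
29 | (3R,3aR,4E,7aS)-7a-methyl-1,5-dioxo-4-{[2,3,5-trimethoxy-4-(propan-2-yl)phenyl]methylidene}octahydroisobenzofuran-3-carboxylic acid | OC(=O)[C@@H]1OC(=O)[C@@]3(C)CCC(=O)/C(=C/c2cc(OC)c(C(C)C)c(OC)c2OC)[C@@H]13 | intermediate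
30 | acid chloride of 29 | ClC(=O)[C@@H]1OC(=O)[C@@]3(C)CCC(=O)/C(=C/c2cc(OC)c(C(C)C)c(OC)c2OC)[C@@H]13 | intermediate
31 | (4S,5R,6R)-11,12,14-trimethoxy-1,7-dioxo-9(10→20)-abeo-abieta-8,10(20),11,13-tetraen-19,6-olide | CC(C)c1c(OC)c(OC)c2c(c1OC)C(=O)[C@@H]1OC(=O)[C@@]3(C)CCC(=O)C(=C2)[C@@H]13 | intermediate
32 | (1R,4S,5R,6R,7S)-1,7-dihydroxy-11,12,14-trimethoxy-9(10→20)-abeo-abieta-8,10(20),11,13-tetraen-19,6-olide | CC(C)c1c(OC)c(OC)c2c(c1OC)[C@H](O)[C@@H]1OC(=O)[C@@]3(C)CC[C@@H](O)C(=C2)[C@@H]13 | intermediate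
33 | (1R,4S,5R,6R,7S)-1,7-dihydroxy-12-methoxy-11,14-dioxo-9(10→20)-abeo-abieta-8,10(20),12-trien-19,6-olide (12-O-methylballotiquinone) | CC(C)C1=C(OC)C(=O)C2=C(C1=O)[C@H](O)[C@@H]1OC(=O)[C@@]3(C)CC[C@@H](O)C(=C2)[C@@H]13 | intermediate
34 | ballotiquinone, (1R,4S,5R,6R,7S)-1,7,12-trihydroxy-11,14-dioxo-9(10→20)-abeo-abieta-8,10(20),12-trien-19,6-olide | CC(C)C1=C(O)C(=O)C2=C(C1=O)[C@H](O)[C@@H]1OC(=O)[C@@]3(C)CC[C@@H](O)C(=C2)[C@@H]13 | target

## Summary and fallbacks

Total step count: 21. Longest linear sequence: 17 steps (7 → 34 through steps 4–8 and 10–21).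

The three steps most likely to fail:

Step 10 (the butenolide is only a moderate dienophile, so the thermal cycloaddition may be slow or poorly regioselective). The fallback sets out from 15 and comes back at 21, replacing steps 10–12 and making 17 unnecessary; it builds ring A by conjugate addition, alkylation and aldol condensation instead of cycloaddition. Copper-mediated conjugate addition of 2-methylallylmagnesium chloride (CuBr·SMe2, Me3SiCl, THF, −78 °C) anti to the C6 side chain gives the trans-4-(2-methylallyl) lactone F1. Claisen formylation (LiN(iPr)2, then HCO2Et) gives the α-hydroxymethylene lactone F2. C-Methylation (K2CO3, MeI, acetone) anti to the C5 substituent gives the α-formyl-α-methyl lactone F3, with the quaternary C4 set as in 21. Ozonolysis (O3, CH2Cl2, −78 °C; Me2S) gives the keto aldehyde F4. Amine-catalysed intramolecular aldol condensation (pyrrolidine, AcOH, toluene, 80 °C) of the methyl ketone onto the non-enolisable aldehyde closes ring A to 21.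

Step 18 (a seven-membered Friedel–Crafts closure with an α-acyloxy acyl chloride may decarbonylate or be slowed by the enone-bearing ring). The fallback sets out from 27 and comes back at 31; it forms the C7–C8 bond by organochromium addition instead of electrophilic acylation. Iodination at C8, the only free ring position (N-iodosuccinimide, CF3CO2H cat., MeCN, 0 °C), gives the iodo alcohol F5. Dess–Martin oxidation gives the iodo aldehyde F6. Intramolecular Nozaki–Hiyama–Kishi addition (CrCl2 in excess, NiCl2 2 mol %, DMF, rt, high dilution), which tolerates the ketone and the lactone, gives the ring B carbinol F7 as a C7 epimer mixture. Dess–Martin oxidation converges both epimers on 31.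

Step 21 (hydroxide can open the lactone, and the product is a base-sensitive hydroxyquinone). The fallback sets out from 33 and comes back at 34 without any hydroxide. Pyrrolidine (MeOH, 0 °C) replaces the C12 methoxy group by addition–elimination to give the 12-(pyrrolidin-1-yl)quinone F8, a vinylogous amide. This is hydrolysed with 1 M aq. HCl in THF at 40 °C to 34, under conditions in which the lactone stays closed.

## Further compounds

F1 | step 10 | (4R,5R)-5-{[tert-butyl(diphenyl)silyl]oxymethyl}-4-(2-methylprop-2-en-1-yl)oxolan-2-one | CC(C)(C)[Si](c1ccccc1)(c1ccccc1)OC[C@@H]1OC(=O)C[C@H]1CC(C)=C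
F2 | step 10 | (4R,5R)-5-{[tert-butyl(diphenyl)silyl]oxymethyl}-3-(hydroxymethylidene)-4-(2-methylprop-2-en-1-yl)oxolan-2-one | CC(C)(C)[Si](c1ccccc1)(c1ccccc1)OC[C@@H]1OC(=O)C(=CO)[C@H]1CC(C)=C
F3 | step 10 | (3R,4R,5R)-5-{[tert-butyl(diphenyl)silyl]oxymethyl}-3-methyl-4-(2-methylprop-2-en-1-yl)-2-oxooxolane-3-carbaldehyde | CC(C)(C)[Si](c1ccccc1)(c1ccccc1)OC[C@@H]1OC(=O)[C@@](C)(C=O)[C@H]1CC(C)=C
F4 | step 10 | (3R,4R,5R)-5-{[tert-butyl(diphenyl)silyl]oxymethyl}-3-methyl-2-oxo-4-(2-oxopropyl)oxolane-3-carbaldehyde | CC(C)(C)[Si](c1ccccc1)(c1ccccc1)OC[C@@H]1OC(=O)[C@@](C)(C=O)[C@H]1CC(C)=O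
F5 | step 18 | (3R,3aR,4E,7aS)-3-(hydroxymethyl)-4-{[2-iodo-3,5,6-trimethoxy-4-(propan-2-yl)phenyl]methylidene}-7a-methyl-3a,6,7,7a-tetrahydroisobenzofuran-1,5(3H,4H)-dione | OC[C@@H]1OC(=O)[C@@]3(C)CCC(=O)/C(=C/c2c(I)c(OC)c(C(C)C)c(OC)c2OC)[C@@H]13
F6 | step 18 | (3R,3aR,4E,7aS)-4-{[2-iodo-3,5,6-trimethoxy-4-(propan-2-yl)phenyl]methylidene}-7a-methyl-1,5-dioxooctahydroisobenzofuran-3-carbaldehyde | O=C[C@@H]1OC(=O)[C@@]3(C)CCC(=O)/C(=C/c2c(I)c(OC)c(C(C)C)c(OC)c2OC)[C@@H]13
F7 | step 18 | (4S,5R,6R)-7-hydroxy-11,12,14-trimethoxy-1-oxo-9(10→20)-abeo-abieta-8,10(20),11,13-tetraen-19,6-olide (both C7 epimers) | CC(C)c1c(OC)c(OC)c2c(c1OC)C(O)[C@@H]1OC(=O)[C@@]3(C)CCC(=O)C(=C2)[C@@H]13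
F8 | step 21 | (1R,4S,5R,6R,7S)-1,7-dihydroxy-11,14-dioxo-12-(pyrrolidin-1-yl)-9(10→20)-abeo-abieta-8,10(20),12-trien-19,6-olide | CC(C)C1=C(N4CCCC4)C(=O)C2=C(C1=O)[C@H](O)[C@@H]1OC(=O)[C@@]3(C)CC[C@@H](O)C(=C2)[C@@H]13
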